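**Plan**
- Ring C is opened at O1–C2 and C3–OH (oxidative chalcone cyclisation), and the C2–C3 bond is cut by an aldol disconnection. This gives a ring B aldehyde and a ring A methyl ketone; the C8–CH2 bond leads back to phloroacetophenone.
- Ring B carries two identical prenyl groups on the adjacent carbons C2' and C3'. The C2'–CH2 and C3'–CH2 bonds are therefore cut together, back to an aryne across C2'–C3', for which the direction of addition does not matter.
- Forward, ring B: 2,4,5-trihydroxybenzaldehyde → bis-MOM ether → C3 bromide → dioxolane → ortho-silyl triflate (steps 1–4), aryne bis-prenylation (step 5), aldehyde release (step 6).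
- Forward, ring A and union: C-prenylation of 2,4,6-trihydroxyacetophenone and bis-MOM protection (steps 7–8), Claisen–Schmidt condensation (step 9), ring C closed last by Algar–Flynn–Oyamada oxidation (step 10), MOM removal (step 11).
- Stereochemistry: the target has no stereocentre. The E-enone of the chalcone (thermodynamic) and the racemic C2/C3 centres of the transient dihydroflavonol both disappear on the way to the flavonol.

Key step: step 5

Remark: ring B intermediates are numbered as benzaldehydes (formyl carbon = C1, the later C1'), so their C2 and C3 are C2' and C3' of the target.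

Step 1
Reactants: 1 2,4,5-trihydroxybenzaldehyde
Product: 2 2-hydroxy-4,5-bis(methoxymethoxy)benzaldehyde
Conditions: MOMCl (2.1 equiv), i-Pr2NEt, CH2Cl2, 0 °C → rt
Reagents that add atoms: chloromethyl methyl ether, COCCl
Why: Williamson-type O-alkylation should cap only the 4- and 5-hydroxyls, because the 2-OH is held in a hydrogen bond to the formyl oxygen and is much less nucleophilic.

Step 2
Reactants: 2 2-hydroxy-4,5-bis(methoxymethoxy)benzaldehyde
Product: 3 3-bromo-2-hydroxy-4,5-bis(methoxymethoxy)benzaldehyde
Conditions: NBS (1.05 equiv), MeCN, 0 °C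
Reagents that add atoms: N-bromosuccinimide, O=C1CCC(=O)N1Br
Why: Electrophilic aromatic bromination should occur at C3 only, since it is the one free position ortho to the free phenol (and ortho to OMOM) while C6 is deactivated by the adjacent formyl group; NBS releases no HBr that could cleave the MOM ethers.

Step 3
Reactants: 3 3-bromo-2-hydroxy-4,5-bis(methoxymethoxy)benzaldehyde
Product: 4 2-bromo-6-(1,3-dioxolan-2-yl)-3,4-bis(methoxymethoxy)phenol
Conditions: TMSOCH2CH2OTMS, TMSOTf (5 mol %), CH2Cl2, −78 → −20 °C; then pyridine, aq. NaHCO3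
Reagents that add atoms: 1,2-bis(trimethylsilyloxy)ethane, C[Si](C)(C)OCCO[Si](C)(C)C
Why: Silyl-triflate-catalysed acetalisation with the bis-silyl ether of ethylene glycol is driven by formation of hexamethyldisiloxane and runs cold and aprotic, which the aryl MOM ethers should tolerate; the dioxolane masks the aldehyde against the organolithium of step 4.

Step 4
Reactants: 4 2-bromo-6-(1,3-dioxolan-2-yl)-3,4-bis(methoxymethoxy)phenol
Product: 7 6-(1,3-dioxolan-2-yl)-3,4-bis(methoxymethoxy)-2-(trimethylsilyl)phenyl trifluoromethanesulfonate, via aryl trimethylsilyl ether 5 (not isolated), via lithium silylphenolate 6 (not isolated)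
Conditions: HMDS, THF, 70 °C, evaporate; n-BuLi, THF, −78 °C; PhNTf2, −78 °C → rt; aq. NH4Cl work-up
Reagents that add atoms: hexamethyldisilazane, C[Si](C)(C)N[Si](C)(C)C; N-phenylbis(trifluoromethanesulfonimide), O=S(=O)(N(c1ccccc1)S(=O)(=O)C(F)(F)F)C(F)(F)F
Why: O-silylation, bromine–lithium exchange and 1,3 O→C silyl migration (retro-Brook rearrangement) put silicon on the carbon that carried bromine, and the released lithium phenolate is trapped as the triflate, which is the standard way to ortho-silylaryl triflates; the acetal and MOM ethers are inert to n-BuLi at −78 °C and to the mild triflating agent.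

Step 5
Reactants: 7 6-(1,3-dioxolan-2-yl)-3,4-bis(methoxymethoxy)-2-(trimethylsilyl)phenyl trifluoromethanesulfonate; 8 prenyl chloride (1-chloro-3-methylbut-2-ene); 9 tributyl(3-methylbut-2-enyl)stannane
Product: 11 2-[4,5-bis(methoxymethoxy)-2,3-bis(3-methylbut-2-enyl)phenyl]-1,3-dioxolane, via aryne 10 (not isolated)
Conditions: Pd2(dba)3·CHCl3 (2.5 mol %), 1,1'-bis(diphenylphosphino)ferrocene (5 mol %), CsF, MeCN, 40 °C
Reagents that add atoms: none
Why: Proposed new method: fluoride attack on silicon with loss of triflate from 7 gives aryne 10, while zerovalent palladium adds oxidatively to prenyl chloride and the stannane transmetalates the resulting prenylpalladium chloride to a bis(prenyl)palladium species; the aryne inserts into the palladium–CH2 bond of the σ-bound prenyl ligand, and reductive elimination from the aryl(prenyl)palladium forms the second C–C bond and returns zerovalent palladium. The closest known reaction type is the palladium-catalysed three-component bis-allylation of arynes with allyl chloride and allyltributylstannane, which has not been shown with two 3,3-disubstituted allyl partners. No ring is closed and no stereocentre is created. The step needs both prenyl units attached through CH2 and not through CMe2: the σ-prenyl ligand binds palladium at its unhindered primary carbon, so insertion gives the first benzylic CH2, and reductive elimination from the aryl(π-prenyl) complex should occur at the less substituted allyl terminus, which the wide-bite-angle diphosphine favours. Orientation of addition across C2'–C3' is irrelevant because the two incoming groups are identical, so the unlike flanking groups (acetal carbon and OMOM) cannot give regioisomers, and exchange between chloride-derived and stannane-derived prenyl units is harmless. The MOM ethers and the dioxolane are inert to CsF and to the catalyst.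

Step 6
Reactants: 11 2-[4,5-bis(methoxymethoxy)-2,3-bis(3-methylbut-2-enyl)phenyl]-1,3-dioxolane
Product: 12 4,5-bis(methoxymethoxy)-2,3-bis(3-methylbut-2-enyl)benzaldehyde
Conditions: PPTS (cat.), acetone–H2O, rt
Reagents that add atoms: water, O
Why: Acid-catalysed acetal hydrolysis should unmask the aldehyde alone, because the aryl dioxolane (oxocarbenium ion stabilised by the para OMOM oxygen) is far more labile than the MOM ethers and the alkenes are untouched by the buffered acid.

Step 7
Reactants: 13 2,4,6-trihydroxyacetophenone; 14 prenyl bromide (1-bromo-3-methylbut-2-ene)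
Product: 15 1-[2,4,6-trihydroxy-3-(3-methylbut-2-enyl)phenyl]ethanone
Conditions: DBU, THF, 0 °C → rt
Reagents that add atoms: none
Why: C-alkylation of the ambident phloroglucinol-type phenolate with one equivalent of prenyl bromide is the established entry to 3-prenylphloroacetophenone; the two free ring positions are equivalent, so only the degree of alkylation has to be controlled.

Step 8
Reactants: 15 1-[2,4,6-trihydroxy-3-(3-methylbut-2-enyl)phenyl]ethanone
Product: 16 1-[2-hydroxy-4,6-bis(methoxymethoxy)-3-(3-methylbut-2-enyl)phenyl]ethanone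
Conditions: MOMCl (2.1 equiv), i-Pr2NEt, CH2Cl2, 0 °C → rt
Reagents that add atoms: chloromethyl methyl ether, COCCl
Why: Williamson-type MOM protection should take the unhindered 4-OH and the more accessible 6-OH, leaving free the 2-OH that the prenyl group pushes into a strong hydrogen bond with the acetyl oxygen; this free OH next to the prenyl group later becomes O1 and so fixes the prenyl at C8.

Step 9
Reactants: 12 4,5-bis(methoxymethoxy)-2,3-bis(3-methylbut-2-enyl)benzaldehyde; 16 1-[2-hydroxy-4,6-bis(methoxymethoxy)-3-(3-methylbut-2-enyl)phenyl]ethanone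
Product: 17 (E)-3-[4,5-bis(methoxymethoxy)-2,3-bis(3-methylbut-2-enyl)phenyl]-1-[2-hydroxy-4,6-bis(methoxymethoxy)-3-(3-methylbut-2-enyl)phenyl]prop-2-en-1-one
Conditions: KOH, EtOH–H2O, rt
Reagents that add atoms: none
Why: Claisen–Schmidt (crossed aldol) condensation of the methyl ketone enolate with the non-enolisable aldehyde, followed by E1cB dehydration, should give the thermodynamically preferred E-enone; MOM ethers and prenyl groups are stable to hydroxide.

Step 10
Reactants: 17 (E)-chalcone from step 9
Product: 19 3-hydroxy-5,7-bis(methoxymethoxy)-2-[4,5-bis(methoxymethoxy)-2,3-bis(3-methylbut-2-enyl)phenyl]-8-(3-methylbut-2-enyl)chromen-4-one, via trans-dihydroflavonol 18 (not isolated)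
Conditions: 30% aq. H2O2, aq. NaOH, MeOH–THF, 0 °C → rt
Reagents that add atoms: hydrogen peroxide, OO
Why: In the Algar–Flynn–Oyamada reaction alkaline hydrogen peroxide oxidises the 2'-hydroxychalcone while the phenolate closes the six-membered ring C at the β-carbon, and the resulting racemic trans-3-hydroxyflavanone is dehydrogenated in situ to the flavonol; the unactivated prenyl alkenes are inert to nucleophilic peroxide.

Step 11
Reactants: 19 tetrakis-MOM flavonol from step 10
Product: 20 Broussoflavonol G
Conditions: 3 M aq. HCl, MeOH, 50 °C, short reaction time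
Reagents that add atoms: none
Why: Acid-catalysed acetal exchange with methanol should remove the four aryl MOM ethers; mild temperature and short exposure are chosen because addition of a freed phenol to its ortho prenyl alkene (chroman formation) is slower than MOM cleavage.

**Compound list**
1 | 2,4,5-trihydroxybenzaldehyde | O=Cc1cc(O)c(O)cc1O | starting material
2 | 2-hydroxy-4,5-bis(methoxymethoxy)benzaldehyde | O=Cc1cc(OCOC)c(OCOC)cc1O | intermediate
3 | 3-bromo-2-hydroxy-4,5-bis(methoxymethoxy)benzaldehyde | O=Cc1cc(OCOC)c(OCOC)c(Br)c1O | intermediate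
4 | 2-bromo-6-(1,3-dioxolan-2-yl)-3,4-bis(methoxymethoxy)phenol | Oc1c(Br)c(OCOC)c(OCOC)cc1C1OCCO1 | intermediate
5 | [2-bromo-6-(1,3-dioxolan-2-yl)-3,4-bis(methoxymethoxy)phenoxy]trimethylsilane (formed in situ) | C[Si](C)(C)Oc1c(Br)c(OCOC)c(OCOC)cc1C1OCCO1 | intermediate
6 | lithium 6-(1,3-dioxolan-2-yl)-3,4-bis(methoxymethoxy)-2-(trimethylsilyl)phenolate (formed in situ) | [Li+].[O-]c1c([Si](C)(C)C)c(OCOC)c(OCOC)cc1C1OCCO1 | intermediate
7 | 6-(1,3-dioxolan-2-yl)-3,4-bis(methoxymethoxy)-2-(trimethylsilyl)phenyl trifluoromethanesulfonate | COCOc1cc(C2OCCO2)c(OS(=O)(=O)C(F)(F)F)c([Si](C)(C)C)c1OCOC | intermediate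
8 | prenyl chloride (1-chloro-3-methylbut-2-ene) | CC(C)=CCCl | starting material
9 | tributyl(3-methylbut-2-enyl)stannane | CCCC[Sn](CCCC)(CCCC)CC=C(C)C | starting material
10 | 3-(1,3-dioxolan-2-yl)-5,6-bis(methoxymethoxy)-1,2-didehydrobenzene (aryne, formed in situ) | COCOC1=C(OCOC)C#CC(C2OCCO2)=C1 | intermediate
11 | 2-[4,5-bis(methoxymethoxy)-2,3-bis(3-methylbut-2-enyl)phenyl]-1,3-dioxolane | COCOc1cc(C2OCCO2)c(CC=C(C)C)c(CC=C(C)C)c1OCOC | intermediate
12 | 4,5-bis(methoxymethoxy)-2,3-bis(3-methylbut-2-enyl)benzaldehyde | COCOc1cc(C=O)c(CC=C(C)C)c(CC=C(C)C)c1OCOC | intermediate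
13 | 2,4,6-trihydroxyacetophenone | CC(=O)c1c(O)cc(O)cc1O | starting material
14 | prenyl bromide (1-bromo-3-methylbut-2-ene) | CC(C)=CCBr | starting material
15 | 1-[2,4,6-trihydroxy-3-(3-methylbut-2-enyl)phenyl]ethanone | CC(=O)c1c(O)cc(O)c(CC=C(C)C)c1O | intermediate
16 | 1-[2-hydroxy-4,6-bis(methoxymethoxy)-3-(3-methylbut-2-enyl)phenyl]ethanone | CC(=O)c1c(OCOC)cc(OCOC)c(CC=C(C)C)c1O | intermediate
17 | (E)-3-[4,5-bis(methoxymethoxy)-2,3-bis(3-methylbut-2-enyl)phenyl]-1-[2-hydroxy-4,6-bis(methoxymethoxy)-3-(3-methylbut-2-enyl)phenyl]prop-2-en-1-one | COCOc1cc(OCOC)c(CC=C(C)C)c(O)c1C(=O)/C=C/c1cc(OCOC)c(OCOC)c(CC=C(C)C)c1CC=C(C)C | intermediate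
18 | (2R*,3R*)-trans-3-hydroxy-5,7-bis(methoxymethoxy)-2-[4,5-bis(methoxymethoxy)-2,3-bis(3-methylbut-2-enyl)phenyl]-8-(3-methylbut-2-enyl)chroman-4-one (racemic, one enantiomer drawn, formed in situ) | COCOc1cc(OCOC)c2c(c1CC=C(C)C)O[C@H](c1cc(OCOC)c(OCOC)c(CC=C(C)C)c1CC=C(C)C)[C@@H](O)C2=O | intermediate
19 | 3-hydroxy-5,7-bis(methoxymethoxy)-2-[4,5-bis(methoxymethoxy)-2,3-bis(3-methylbut-2-enyl)phenyl]-8-(3-methylbut-2-enyl)chromen-4-one | COCOc1cc(OCOC)c2c(=O)c(O)c(-c3cc(OCOC)c(OCOC)c(CC=C(C)C)c3CC=C(C)C)oc2c1CC=C(C)C | intermediate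
20 | Broussoflavonol G, 2-[4,5-dihydroxy-2,3-bis(3-methylbut-2-enyl)phenyl]-3,5,7-trihydroxy-8-(3-methylbut-2-enyl)chromen-4-one | CC(C)=CCc1c(-c2oc3c(CC=C(C)C)c(O)cc(O)c3c(=O)c2O)cc(O)c(O)c1CC=C(C)C | target

**Step count**
Total: 11 steps. Longest linear sequence: 9 steps (1, 2, 3, 4, 5, 6, 9, 10, 11); the ring A ketone is made in 2 steps (7, 8) and joins at step 9.

**Steps most likely to fail**

Step 5. The bis(prenyl)palladium species may be too hindered to capture the aryne before the aryne oligomerises, or one prenyl unit may bond through its tertiary terminus. The fallback uses known cross-coupling chemistry and sets out from bromophenol 4. Triflation (Tf2O, pyridine, CH2Cl2, 0 °C) should give 2-bromo-6-(1,3-dioxolan-2-yl)-3,4-bis(methoxymethoxy)phenyl trifluoromethanesulfonate F1. A twofold Stille coupling of its C–Br and C–OTf bonds with stannane 9 (Pd(PPh3)4, LiCl, CuI, DMF, 90 °C) would then form the same two aryl–CH2 bonds with linear prenyl attachment. This path returns to the route at compound 11.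

Step 10. With the 6'-OMOM group and the ortho-substituted ring B, the phenolate may attack the α-carbon in a five-membered closure and lead to the aurone instead of the flavonol. The fallback sets out from chalcone 17 and separates ring closure from C3 oxygenation. Intramolecular oxa-Michael addition (NaOAc, EtOH, reflux) should give the racemic flavanone 5,7-bis(methoxymethoxy)-2-[4,5-bis(methoxymethoxy)-2,3-bis(3-methylbut-2-enyl)phenyl]-8-(3-methylbut-2-enyl)chroman-4-one F2. Dehydrogenation with I2 in pyridine at 90 °C would give the corresponding flavone, 5,7-bis(methoxymethoxy)-2-[4,5-bis(methoxymethoxy)-2,3-bis(3-methylbut-2-enyl)phenyl]-8-(3-methylbut-2-enyl)chromen-4-one F3. C3 lithiation with LiN(i-Pr)2 in THF at −78 °C, borylation with B(OMe)3 and oxidation with H2O2–AcOH would install the 3-hydroxyl. This path returns to the route at compound 19.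

Step 11. Once a phenol next to a prenyl group is freed, acid-catalysed addition of that phenol to the alkene (chroman formation) may compete with cleavage of the remaining MOM ethers. The fallback sets out from compound 19 and avoids Brønsted acid. TESOTf with 2,2'-bipyridyl in CH2Cl2 at 0 °C should exchange each aryl MOM ether for a triethylsilyl ether and silylate the 3-OH, giving 3,5,7-tris(triethylsilyloxy)-2-[4,5-bis(triethylsilyloxy)-2,3-bis(3-methylbut-2-enyl)phenyl]-8-(3-methylbut-2-enyl)chromen-4-one F4. KHF2 in MeOH at room temperature would then cleave the aryl silyl ethers under near-neutral conditions. This path returns to the route at compound 20.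

**Further compounds**
F1 | step 5 | 2-bromo-6-(1,3-dioxolan-2-yl)-3,4-bis(methoxymethoxy)phenyl trifluoromethanesulfonate | COCOc1cc(C2OCCO2)c(OS(=O)(=O)C(F)(F)F)c(Br)c1OCOC
F2 | step 10 | 5,7-bis(methoxymethoxy)-2-[4,5-bis(methoxymethoxy)-2,3-bis(3-methylbut-2-enyl)phenyl]-8-(3-methylbut-2-enyl)chroman-4-one (racemic) | COCOc1cc(OCOC)c2c(c1CC=C(C)C)OC(c1cc(OCOC)c(OCOC)c(CC=C(C)C)c1CC=C(C)C)CC2=O
F3 | step 10 | 5,7-bis(methoxymethoxy)-2-[4,5-bis(methoxymethoxy)-2,3-bis(3-methylbut-2-enyl)phenyl]-8-(3-methylbut-2-enyl)chromen-4-one | COCOc1cc(OCOC)c2c(=O)cc(-c3cc(OCOC)c(OCOC)c(CC=C(C)C)c3CC=C(C)C)oc2c1CC=C(C)C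
F4 | step 11 | 3,5,7-tris(triethylsilyloxy)-2-[4,5-bis(triethylsilyloxy)-2,3-bis(3-methylbut-2-enyl)phenyl]-8-(3-methylbut-2-enyl)chromen-4-one | CC[Si](CC)(CC)Oc1cc(O[Si](CC)(CC)CC)c2c(=O)c(O[Si](CC)(CC)CC)c(-c3cc(O[Si](CC)(CC)CC)c(O[Si](CC)(CC)CC)c(CC=C(C)C)c3CC=C(C)C)oc2c1CC=C(C)C
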